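In percent of the J charged, a charge of Q reads as its equivalents cQ/cJ: Tuesday's has 2.00%, its loss ratio, and Wednesday's has 2.00%.

| setting | south-east | north | south | Wednesday's | Tuesday's |
|---|---|---|---|---|---|
| J | 18 mM | 38 mM | 13 mM | 25 mM | 13 mM |
| Q | 0.26 mM | 0.26 mM | 0.40 mM | 0.500 mM | 0.260 mM |
| remark | run made earlier | run made earlier | run made earlier |  |  |
| time |  |  |  | 30 h | 30 h |

- south-east (time / h: L / %, J / %): 2.50: 90.5, 10.7; 4.00: 91.8, 4.4; 6.00: 95.6, 4.5; 10.0: 94.7, 2.0; 20.0: 95.8, 1.3; 30.0: 98.0, 0.5
- north (time / h: L / %, J / %): 2.50: 93.9, 4.2; 4.00: 97.4, 2.0; 6.00: 96.2, 0.8; 10.0: 99.2, 1.1; 20.0: 99.6, 0; 30.0: 99.7, 0.2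
- south (time / h: L / %, J / %): 6.00: 92.4, 5.9; 12.0: 93.9, 1.8; 20.0: 95.2, 0; 25.0: 95.6, 0.7; 30.0: 93.9, 3.0

(readings scatter by 1 percentage point)

- the flask that ends with the higher amount of L, in percent of the J charged, or "neither" when 2 percentage points or less lies between them (Wednesday's / Tuesday's / neither)
- final L, as a percentage of the J charged, in Wednesday's
- final L, as a percentage of the J charged, in Tuesday's

- percentages count the J that a species holds: one L counts as two
- a reading or a percentage of L counts all its forms, free or not

In the south run, from 12.0 h on, L and J together fell short of the charge by 3.98% on average, against a loss ratio of 3.08%, and with readings good to 1 percentage point I took this as about one J lost per Q. I then read the north run's 4.2% of J at 2.50 h as second-order decay and scaled it by cJ·t, which by my estimate gave 1.06% of J in Tuesday's and 0.552% in Wednesday's. Subtracting loss ratio and leftover J, I reckoned 96.9% of L for Tuesday's and 97.4% for Wednesday's, a gap smaller than the margin.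

The forecast gave 96% for Wednesday's and 95.5% for Tuesday's, lower than my figures, with the answer neither, reasoning “so L is lost in proportion to Q/J”.

Wednesday's gave 97.5% and Tuesday's 97.0%, so the answer is neither.

    J + Q → D (k = 160 M⁻¹ h⁻¹)
    X ⇌ L, rate k2*(cs2 - [L]) while solid is left; crystals form when [L] > cs2 (solubility = 5.20 mM, k = 24.0 h⁻¹)
    2 J → L (k = 110 M⁻¹ h⁻¹)

Tuesday's held D at 1.92% at 30.0 h, against its loss ratio of 2.00%. Its neighbour, charged with 5.2 mM of J and the same Q, has a loss ratio of 5.00%. The same scaling of the north run's reading gives 2.60% of J for that neighbour, so subtracting loss ratio and leftover J reckons 92.4% of L, and that neighbour ended with L at 92.8%.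

The data come from a simulation for an exercise; the scatter is artificial.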